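**Retrosynthetic overview**
1. The target comes from its bis-O-benzyl ether by one closing hydrogenolysis.
2. The key cut is the C1–aryl bond. The β-carbon of the C3 ketone acts as the nucleophile, as a palladium homoenolate released from a 1-substituted cyclopropanol, and couples with the guaiacyl bromide.
3. The cyclopropanol comes from the (R)-β-hydroxy ester and EtMgBr (Kulinkovich), so C1 and C2 come from the Grignard reagent.
4. The C5 stereocentre comes from Ru/(R)-BINAP hydrogenation of a β-keto ester. That ester is made by Heck arylation/isomerisation of ethyl 3-hydroxypent-4-enoate (acrolein + ethyl acetate) with the syringyl bromide.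
5. Rings: both arenes are bought. The only ring made is the sacrificial cyclopropane (step 5), which is opened again in step 6.

Assumption: the [C@H] centre of the given SMILES reads as (5R) (OH > C4 > C6 > H), and the benzyl ether of 4-bromo-2-methoxyphenol is taken as a catalogue compound.

**Route**

Step 1
Reactants: 1 ethyl acetate; 2 acrolein (prop-2-enal)
Product: 4 rac-ethyl 3-hydroxypent-4-enoate, via lithium ester enolate 3 (not isolated)
Conditions: LiN(iPr)2 (1.05 equiv), THF, −78 °C; then 2; AcOH quench at −78 °C
Reagents that add atoms: none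
Why: Directed aldol addition of a preformed lithium ester enolate: at −78 °C enolate 3 adds 1,2 to acrolein faster than it adds 1,4 or self-condenses, and the racemic carbinol is acceptable because this centre is erased in step 3.

Step 2
Reactants: 5 4-bromo-2,6-dimethoxyphenol; 6 benzyl bromide
Product: 7 2-(benzyloxy)-5-bromo-1,3-dimethoxybenzene
Conditions: K2CO3 (1.5 equiv), DMF, 60 °C
Reagents that add atoms: benzyl bromide (6), BrCc1ccccc1
Why: Williamson ether synthesis: the phenoxide of 5 displaces bromide from 6 by SN2, masking the acidic, easily oxidised syringyl OH for the Grignard and palladium steps with a group that leaves by hydrogenolysis at the end.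

Step 3
Reactants: 7 2-(benzyloxy)-5-bromo-1,3-dimethoxybenzene; 4 rac-ethyl 3-hydroxypent-4-enoate (1.5 equiv)
Product: 9 ethyl 5-[4-(benzyloxy)-3,5-dimethoxyphenyl]-3-oxopentanoate, via enol 8 (not isolated)
Conditions: Pd(OAc)2 (3 mol %), P(o-tol)3 (6 mol %), NaHCO3 (1.5 equiv), DMF, 95 °C
Reagents that add atoms: none
Why: Mizoroki–Heck arylation of a secondary allylic alcohol with redox isomerisation: after oxidative addition of 7 the aryl group goes to the terminal alkene carbon, β-hydride elimination takes the carbinol C–H to give enol 8, and tautomerisation gives the saturated β-keto ester, the same manifold that turns but-3-en-2-ol and aryl bromides into 4-arylbutan-2-ones.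

Step 4
Reactants: 9 ethyl 5-[4-(benzyloxy)-3,5-dimethoxyphenyl]-3-oxopentanoate
Product: 10 ethyl (3R)-5-[4-(benzyloxy)-3,5-dimethoxyphenyl]-3-hydroxypentanoate
Conditions: RuCl2[(R)-BINAP] (0.5 mol %), H2 (50 bar), EtOH, 50 °C
Reagents that add atoms: none
Why: Noyori asymmetric hydrogenation of a β-keto ester: the ester carbonyl chelates ruthenium and the (R)-BINAP pocket passes hydride to one ketone face only, setting the (3R)-carbinol (typically 97–99% ee, same sense as methyl acetoacetate to methyl (R)-3-hydroxybutanoate), while aryl benzyl ethers are inert to this homogeneous catalyst.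

Step 5
Reactants: 10 ethyl (3R)-5-[4-(benzyloxy)-3,5-dimethoxyphenyl]-3-hydroxypentanoate; 11 ethylmagnesium bromide
Product: 13 1-{(2R)-4-[4-(benzyloxy)-3,5-dimethoxyphenyl]-2-hydroxybutyl}cyclopropan-1-ol, via titanacyclopropane 12 (not isolated)
Conditions: EtMgBr (4 equiv, slow addition), Ti(OiPr)4 (0.3 equiv), THF, 0 °C to rt; then H2O, filter through Celite
Reagents that add atoms: ethylmagnesium bromide (11), CC[Mg]Br
Why: Kulinkovich cyclopropanation: titanacyclopropane 12 acts as a 1,2-dicarbanion and adds twice to the ester carbonyl with loss of ethoxide, the first equivalent of Grignard reagent only deprotonates the carbinol (free hydroxy esters and lactones are known substrates), and the C–O stereocentre is not touched.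

Step 6 (key step)
Reactants: 13 1-{(2R)-4-[4-(benzyloxy)-3,5-dimethoxyphenyl]-2-hydroxybutyl}cyclopropan-1-ol; 14 1-(benzyloxy)-4-bromo-2-methoxybenzene
Product: 16 (5R)-1-[4-(benzyloxy)-3-methoxyphenyl]-7-[4-(benzyloxy)-3,5-dimethoxyphenyl]-5-hydroxyheptan-3-one, via arylpalladium homoenolate 15 (not isolated)
Conditions: Pd(OAc)2 (5 mol %), XPhos (10 mol %), Cs2CO3 (1.5 equiv), toluene, 70 °C, argon
Reagents that add atoms: none
Why: Palladium-catalysed ring-opening cross-coupling of a tertiary cyclopropanol with an aryl bromide (ketone homoenolate arylation): after oxidative addition of 14 to zerovalent palladium the strained, more acidic tertiary cyclopropanol binds as its alkoxide, strain-driven β-carbon elimination gives homoenolate 15, in which the normally electrophilic β-carbon of the new C3 ketone is the nucleophilic partner of the equally electrophilic aryl bromide carbon, bulky XPhos drives C–C reductive elimination ahead of β-hydride elimination, and the remote (R)-carbinol stays a spectator.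

Step 7
Reactants: 16 (5R)-1-[4-(benzyloxy)-3-methoxyphenyl]-7-[4-(benzyloxy)-3,5-dimethoxyphenyl]-5-hydroxyheptan-3-one
Product: 17 (5R)-5-hydroxy-7-(4-hydroxy-3,5-dimethoxyphenyl)-1-(4-hydroxy-3-methoxyphenyl)heptan-3-one (target)
Conditions: H2 (1 atm), 10% Pd/C, EtOAc–EtOH, rt
Reagents that add atoms: none
Why: Catalytic hydrogenolysis: both aryl benzyl ethers are cleaved on Pd/C under neutral conditions that leave the aliphatic ketone, the aryl methyl ethers and the acid- and base-sensitive β-hydroxy ketone (hence C5) unchanged.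

**Compound list**
1 | ethyl acetate | CCOC(C)=O | starting material
2 | acrolein | C=CC=O | starting material
3 | lithium 1-ethoxyethen-1-olate (lithium enolate of ethyl acetate) | [Li+].[O-]C(=C)OCC | intermediate
4 | rac-ethyl 3-hydroxypent-4-enoate | CCOC(=O)CC(O)C=C | intermediate
5 | 4-bromo-2,6-dimethoxyphenol | COc1cc(Br)cc(OC)c1O | starting material
6 | benzyl bromide | BrCc1ccccc1 | starting material
7 | 2-(benzyloxy)-5-bromo-1,3-dimethoxybenzene | COc1cc(Br)cc(OC)c1OCc1ccccc1 | intermediate
8 | ethyl 5-[4-(benzyloxy)-3,5-dimethoxyphenyl]-3-hydroxypent-3-enoate (enol form of 9) | CCOC(=O)CC(O)=CCc1cc(OC)c(OCc2ccccc2)c(OC)c1 | intermediate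
9 | ethyl 5-[4-(benzyloxy)-3,5-dimethoxyphenyl]-3-oxopentanoate | CCOC(=O)CC(=O)CCc1cc(OC)c(OCc2ccccc2)c(OC)c1 | intermediate
10 | ethyl (3R)-5-[4-(benzyloxy)-3,5-dimethoxyphenyl]-3-hydroxypentanoate | CCOC(=O)C[C@H](O)CCc1cc(OC)c(OCc2ccccc2)c(OC)c1 | intermediate
11 | ethylmagnesium bromide | CC[Mg]Br | starting material
12 | diisopropoxytitanacyclopropane, (iPrO)2Ti(C2H4) | CC(C)O[Ti]1(CC1)OC(C)C | intermediate
13 | 1-{(2R)-4-[4-(benzyloxy)-3,5-dimethoxyphenyl]-2-hydroxybutyl}cyclopropan-1-ol | OC1(C[C@H](O)CCc2cc(OC)c(OCc3ccccc3)c(OC)c2)CC1 | intermediate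
14 | 1-(benzyloxy)-4-bromo-2-methoxybenzene | COc1cc(Br)ccc1OCc1ccccc1 | starting material
15 | [4-(benzyloxy)-3-methoxyphenyl][(5R)-7-(4-benzyloxy-3,5-dimethoxyphenyl)-5-hydroxy-3-oxoheptyl]palladium (XPhos on palladium not drawn) | COc1cc([Pd]CCC(=O)C[C@H](O)CCc2cc(OC)c(OCc3ccccc3)c(OC)c2)ccc1OCc1ccccc1 | intermediate
16 | (5R)-1-[4-(benzyloxy)-3-methoxyphenyl]-7-[4-(benzyloxy)-3,5-dimethoxyphenyl]-5-hydroxyheptan-3-one | COc1cc(CCC(=O)C[C@H](O)CCc2cc(OC)c(OCc3ccccc3)c(OC)c2)ccc1OCc1ccccc1 | intermediate
17 | (5R)-5-hydroxy-7-(4-hydroxy-3,5-dimethoxyphenyl)-1-(4-hydroxy-3-methoxyphenyl)heptan-3-one | COc1cc(CCC(=O)C[C@H](O)CCc2cc(OC)c(O)c(OC)c2)ccc1O | target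

**Step count**
Total steps: 7. Longest linear sequence: 6 steps (5 → 7 → 9 → 10 → 13 → 16 → 17). Step 1 is a one-step side branch.

**Steps most likely to fail**

1) Step 6.
- Risks: β-hydride elimination of 15 to the vinyl ketone; protonation of 15 by the free carbinol to the ethyl ketone; carbonate-induced retro-aldol or dehydration of 16.
- Fallback: it sets out from 13 and comes back at 16. The β-carbon remains the reversed-polarity partner, but it is generated on nickel from an enone under base-free, reducing conditions. Et3SiCl and imidazole (CH2Cl2, −20 °C) silylate only the secondary hydroxyl and give the secondary triethylsilyl ether F1. Pd(OAc)2 (10 mol %), pyridine and O2 (1 atm) in toluene at 60 °C then use the unwanted pathway on purpose (ring opening on divalent palladium, then β-hydride elimination) and give the vinyl ketone F2. NiCl2(dme) (10 mol %), neocuproine, Mn powder and Et3SiCl in DMF at 40 °C join F2 with 14 in a reductive conjugate arylation, where the silyl-activated enone and the aryl bromide are both electrophiles, giving the enol silane F3. AcOH–THF–H2O at rt removes both silyl groups and gives 16.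

2) Step 5.
- Risks: the chelating magnesium β-alkoxide slows titanium turnover, so plain ethyl addition to the ester (tertiary carbinol) competes and conversion stalls.
- Fallback: it sets out from 10 and comes back at 13, leaving titanium chemistry altogether. Sm powder and CH2I2 (5 equiv each) in THF at 50 °C give a samarium carbenoid that converts the ester into the iodomethyl ketone F4. This is reduced by divalent samarium and cyclopropanated by a second carbenoid in the same flask. Compound 13 is thus reached in one operation, with C1 and C2 coming from CH2I2.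

3) Step 3.
- Risks: slow oxidative addition of the electron-rich bromide; β-hydride elimination toward the benzylic side (styrenyl allylic alcohol); loss of 4 by palladium hydride isomerisation.
- Fallback: it sets out from 7 and comes back at 9, replacing the Heck reaction by an enolate alkylation and making step 1 unnecessary. Bromine–lithium exchange on 7 (n-BuLi, THF, −78 °C) and trapping with paraformaldehyde give the benzylic alcohol F5. PBr3 (Et2O, 0 °C) gives the benzylic bromide F6. Ethyl acetoacetate, deprotonated twice (NaH, then n-BuLi, THF, 0 °C), is alkylated by F6 at its terminal carbon (Weiler dianion alkylation) and gives 9.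

**Further compounds**
F1 | step 6 | 1-{(2R)-4-[4-(benzyloxy)-3,5-dimethoxyphenyl]-2-[(triethylsilyl)oxy]butyl}cyclopropan-1-ol | OC1(C[C@H](O[Si](CC)(CC)CC)CCc2cc(OC)c(OCc3ccccc3)c(OC)c2)CC1
F2 | step 6 | (5R)-7-[4-(benzyloxy)-3,5-dimethoxyphenyl]-5-[(triethylsilyl)oxy]hept-1-en-3-one | C=CC(=O)C[C@H](O[Si](CC)(CC)CC)CCc1cc(OC)c(OCc2ccccc2)c(OC)c1
F3 | step 6 | (5R)-1-[4-(benzyloxy)-3-methoxyphenyl]-7-[4-(benzyloxy)-3,5-dimethoxyphenyl]-3,5-bis[(triethylsilyl)oxy]hept-2-ene | COc1cc(CC=C(O[Si](CC)(CC)CC)C[C@H](O[Si](CC)(CC)CC)CCc2cc(OC)c(OCc3ccccc3)c(OC)c2)ccc1OCc1ccccc1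
F4 | step 5 | (4R)-6-[4-(benzyloxy)-3,5-dimethoxyphenyl]-4-hydroxy-1-iodohexan-2-one | ICC(=O)C[C@H](O)CCc1cc(OC)c(OCc2ccccc2)c(OC)c1
F5 | step 3 | [4-(benzyloxy)-3,5-dimethoxyphenyl]methanol | COc1cc(CO)cc(OC)c1OCc1ccccc1
F6 | step 3 | 2-(benzyloxy)-5-(bromomethyl)-1,3-dimethoxybenzene | COc1cc(CBr)cc(OC)c1OCc1ccccc1
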